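**Plan**

- Enabling feature: in the cyclohexa-2,5-dienone ring (C1 carbonyl, C2 carrying the benzofuranylmethyl group, C3, C4 the quaternary methyl ether with the Z-cinnamyl arm, C5 the enol-ether carbon, C6), C4 and C5 are a carbinol carbon next to a carbonyl-level carbon, i.e. a cyclic α-ketol in disguise.
- Retrosynthetic cuts, in order: the C2–CH2 bond to the benzofuran (Negishi); the C2=C3 and C5=C6 unsaturation and both O-methyl groups; the ring bond C4–C5 (carbene-catalysed crossed benzoin of an acyclic keto aldehyde); finally the chain bonds made by acetylide–epoxide opening and acetoacetate γ-allylation.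
- Forward order: the chain is assembled in steps 1–7, the carbocycle closes in step 8 (the only ring formed on the main line), and steps 9–13 adjust it to an enol triflate. The benzofuran ring is built separately by a Rap–Stoermer annulation (steps 14–18), joined in step 19 and desilylated in step 20.
- Stereochemistry: the single stereocentre C4 (R in the target, S in the ketol only because CIP priorities change) is set by the chiral triazolylidene in step 8 and, being quaternary, cannot epimerise afterwards. The Z-alkene comes from the Lindlar semihydrogenation in step 6.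

Key step: step 8

Assumption: the route is written for the enantiomer of the aminoindanol-derived triazolium salt that favours the (S)-ketol 13; both antipodes are commercially available.
Ring locants C1–C6 in the Why lines are those of the target dienone.

**Route**

Step 1
Reactants: 1 methyl acetoacetate; 2 allyl bromide
Product: 3 methyl 3-oxohept-6-enoate
Conditions: NaH, THF, 0 °C; n-BuLi, 0 °C; then 2, 0 → 23 °C; aq. HCl work-up
Reagents that add atoms: none
Why: The Huckin–Weiler dianion of the β-keto ester is alkylated only at its terminal γ-carbon by the allylic bromide (dianion γ-alkylation).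

Step 2
Reactants: 3 methyl 3-oxohept-6-enoate; 4 ethylene glycol
Product: 5 methyl 2-[2-(but-3-en-1-yl)-1,3-dioxolan-2-yl]acetate
Conditions: p-TsOH·H2O (cat.), toluene, reflux, Dean–Stark
Reagents that add atoms: none
Why: Acid-catalysed ketalisation with azeotropic removal of water masks the ketone that becomes C1, leaving the ester and the terminal alkene untouched.

Step 3
Reactants: 5 methyl 2-[2-(but-3-en-1-yl)-1,3-dioxolan-2-yl]acetate
Product: 6 2-[2-(but-3-en-1-yl)-1,3-dioxolan-2-yl]ethan-1-ol
Conditions: LiAlH4, THF, 0 °C; NaOH/H2O work-up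
Reagents that add atoms: none
Why: LiAlH4 ester reduction gives the primary alcohol while ketal and isolated alkene are inert, and removing the ester at this point keeps an acyl electrophile out of the alkynylation in step 5.

Step 4
Reactants: 6 2-[2-(but-3-en-1-yl)-1,3-dioxolan-2-yl]ethan-1-ol
Product: 7 rac-2-{2-[2-(oxiran-2-yl)ethyl]-1,3-dioxolan-2-yl}ethan-1-ol
Conditions: mCPBA, NaHCO3, CH2Cl2, 0 → 23 °C
Reagents that add atoms: 3-chloroperoxybenzoic acid (mCPBA), O=C(OO)c1cccc(Cl)c1
Why: Prilezhaev epoxidation of the terminal alkene under buffered conditions that spare the ketal; the epoxide may be racemic because its carbinol carbon becomes the C4 ketone in step 7.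

Step 5
Reactants: 7 rac-2-{2-[2-(oxiran-2-yl)ethyl]-1,3-dioxolan-2-yl}ethan-1-ol; 8 phenylacetylene
Product: 10 rac-1-[2-(2-hydroxyethyl)-1,3-dioxolan-2-yl]-6-phenylhex-5-yn-3-ol, via lithium phenylacetylide 9 (not isolated)
Conditions: 8, n-BuLi, THF, −78 °C; BF3·OEt2, −78 °C; then 7, −78 °C
Reagents that add atoms: n-butyllithium, [Li]CCCC (lithium retained only in intermediate 9)
Why: Yamaguchi–Hirao alkynylation opens the terminal epoxide at its unsubstituted carbon at −78 °C, one extra equivalent of acetylide being spent on the free hydroxyl and premixing of acetylide and BF3 keeping free Lewis acid away from the ketal.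

Step 6
Reactants: 10 rac-1-[2-(2-hydroxyethyl)-1,3-dioxolan-2-yl]-6-phenylhex-5-yn-3-ol
Product: 11 rac-(5Z)-1-[2-(2-hydroxyethyl)-1,3-dioxolan-2-yl]-6-phenylhex-5-en-3-ol
Conditions: H2 (1 atm), Pd/CaCO3 poisoned with Pb(OAc)2 (Lindlar catalyst), quinoline, EtOAc, 23 °C
Reagents that add atoms: none
Why: Lindlar semihydrogenation delivers both hydrogens to the same face of the alkyne on the poisoned Pd surface, which fixes the Z geometry of the styryl double bond, with quinoline holding back over-reduction.

Step 7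
Reactants: 11 rac-(5Z)-1-[2-(2-hydroxyethyl)-1,3-dioxolan-2-yl]-6-phenylhex-5-en-3-ol
Product: 12 2-{2-[(5Z)-3-oxo-6-phenylhex-5-en-1-yl]-1,3-dioxolan-2-yl}acetaldehyde
Conditions: Dess–Martin periodinane, NaHCO3, CH2Cl2, 0 → 23 °C
Reagents that add atoms: none
Why: Dess–Martin oxidation takes the primary alcohol to the aldehyde and the homoallylic secondary alcohol to the β,γ-unsaturated ketone under buffered, near-neutral conditions that neither conjugate the Z-alkene nor open the ketal.

Step 8
Reactants: 12 2-{2-[(5Z)-3-oxo-6-phenylhex-5-en-1-yl]-1,3-dioxolan-2-yl}acetaldehyde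
Product: 13 (8S)-8-hydroxy-8-[(2Z)-3-phenylprop-2-en-1-yl]-1,4-dioxaspiro[4.5]decan-7-one
Conditions: cis-2-(pentafluorophenyl)-5a,10b-dihydro-4H,6H-indeno[2,1-b][1,2,4]triazolo[4,3-d][1,4]oxazin-2-ium tetrafluoroborate (15 mol %, enantiomer chosen for the S configuration of 13), Et3N (12 mol %), toluene, 23 °C, argon
Reagents that add atoms: none
Why: Et3N reversibly deprotonates the triazolium salt, the carbene adds to the aldehyde carbon (future C5), proton transfer gives the nucleophilic enaminol (Breslow intermediate), this adds to the ketone carbon (future C4), and collapse of the adduct releases the carbene and the tertiary α-ketol. The closest known reaction type is the carbene-catalysed enantioselective intramolecular crossed aldehyde–ketone benzoin that gives six-membered cyclic α-ketols. The ring closes in 6-exo-trig fashion on the ketone carbonyl, helped by the gem-dialkoxy carbon in the tether. The new stereocentre C4 is controlled by the catalyst: the fused aminoindane framework blocks one face of the enaminol, and the enaminol O–H···O=C hydrogen bond holds the ketone so that the tether methylene and the cinnamyl arm fall into different quadrants. The step needs chemoselectivity and freedom from enolisation: only the aldehyde can become the acyl-anion equivalent and only the ketone six atoms away is within reach, while a weak amine base in less than the catalyst amount leaves the β,γ-unsaturated Z-styryl ketone and the β-ketal aldehyde unenolised.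

Step 9
Reactants: 13 (8S)-8-hydroxy-8-[(2Z)-3-phenylprop-2-en-1-yl]-1,4-dioxaspiro[4.5]decan-7-one
Product: 14 (8S)-8-methoxy-8-[(2Z)-3-phenylprop-2-en-1-yl]-1,4-dioxaspiro[4.5]decan-7-one
Conditions: KN(SiMe3)2, THF, −78 °C; MeOTf, −78 °C
Reagents that add atoms: methyl trifluoromethanesulfonate (MeOTf), COS(=O)(=O)C(F)(F)F
Why: Williamson-type O-methylation of the potassium alkoxide of the tertiary α-ketol with MeOTf at −78 °C, where the hydroxyl is far more acidic than the ketone α-methylene, so C-methylation, ketol shift and retro-allylation should not intervene.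

Step 10
Reactants: 14 (8S)-8-methoxy-8-[(2Z)-3-phenylprop-2-en-1-yl]-1,4-dioxaspiro[4.5]decan-7-one
Product: 16 (4S)-3,4-dimethoxy-4-[(2Z)-3-phenylprop-2-en-1-yl]cyclohex-2-en-1-one, via enol ether ketal 15 (not isolated)
Conditions: KN(SiMe3)2, 18-crown-6, THF, −78 °C; MeOTf; then aq. oxalic acid, THF, 0 °C
Reagents that add atoms: methyl trifluoromethanesulfonate (MeOTf), COS(=O)(=O)C(F)(F)F; water, O
Why: Only C6 can enolise because C4 is quaternary, the crown-separated potassium enolate is methylated on oxygen by the hard triflate (enolate O-alkylation), and mild acid then ionises the allylic ketal so that water enters at unhindered C1 and releases the vinylogous ester with the methoxy group fixed on C5.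

Step 11
Reactants: 16 (4S)-3,4-dimethoxy-4-[(2Z)-3-phenylprop-2-en-1-yl]cyclohex-2-en-1-one
Product: 17 (4R)-6-hydroxy-3,4-dimethoxy-4-[(2Z)-3-phenylprop-2-en-1-yl]cyclohex-2-en-1-one (both carbinol epimers)
Conditions: KN(SiMe3)2, THF, −78 °C; 3-phenyl-2-(phenylsulfonyl)oxaziridine, −78 °C; then AcOH
Reagents that add atoms: 3-phenyl-2-(phenylsulfonyl)oxaziridine, O=S(=O)(c1ccccc1)N1OC1c1ccccc1
Why: Kinetic deprotonation of the vinylogous ester can occur only at the α′-methylene C2 (Stork–Danheiser regiochemistry) and the enolate is hydroxylated by the N-sulfonyloxaziridine (Davis oxidation); the carbinol configuration is irrelevant because it is oxidised in step 12.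

Step 12
Reactants: 17 (4R)-6-hydroxy-3,4-dimethoxy-4-[(2Z)-3-phenylprop-2-en-1-yl]cyclohex-2-en-1-one
Product: 19 (4R)-2-hydroxy-4,5-dimethoxy-4-[(2Z)-3-phenylprop-2-en-1-yl]cyclohexa-2,5-dien-1-one, via 1,2-dione 18 (not isolated)
Conditions: Dess–Martin periodinane, NaHCO3, CH2Cl2, 23 °C
Reagents that add atoms: none
Why: Dess–Martin oxidation of the α-hydroxy ketone gives the 1,2-dione, whose C2 carbonyl can enolise only toward C3, so it should settle as the cross-conjugated diosphenol with the C2=C3 double bond placed unambiguously.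

Step 13
Reactants: 19 (4R)-2-hydroxy-4,5-dimethoxy-4-[(2Z)-3-phenylprop-2-en-1-yl]cyclohexa-2,5-dien-1-one
Product: 20 (3R)-3,4-dimethoxy-6-oxo-3-[(2Z)-3-phenylprop-2-en-1-yl]cyclohexa-1,4-dien-1-yl trifluoromethanesulfonate
Conditions: PhNTf2, Et3N, DMAP (cat.), CH2Cl2, 0 → 23 °C
Reagents that add atoms: N-phenylbis(trifluoromethanesulfonimide) (PhNTf2), O=S(=O)(N(c1ccccc1)S(=O)(=O)C(F)(F)F)C(F)(F)F
Why: The acidic diosphenol hydroxyl is sulfonylated by PhNTf2 (enol triflate formation), a reagent mild enough to leave the vinylogous ester carbonyl alone.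

Step 14
Reactants: 21 2-hydroxy-4-methoxybenzophenone
Product: 23 2,5-dihydroxy-4-methoxybenzophenone, via potassium aryl sulfate 22 (not isolated)
Conditions: K2S2O8, aq. KOH, 0 → 23 °C; then HCl, 80 °C
Reagents that add atoms: potassium peroxodisulfate (K2S2O8), [K+].[K+].[O-]S(=O)(=O)OOS(=O)(=O)[O-]
Why: Elbs persulfate oxidation, in which the phenoxide attacks a peroxide oxygen through its free para carbon and acid hydrolysis of the aryl sulfate then unveils the hydroquinone.

Step 15
Reactants: 23 2,5-dihydroxy-4-methoxybenzophenone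
Product: 24 2-hydroxy-4-methoxy-5-(triisopropylsilyloxy)benzophenone
Conditions: i-Pr3SiCl, imidazole, DMF, 0 °C
Reagents that add atoms: chlorotriisopropylsilane (i-Pr3SiCl), CC(C)[Si](Cl)(C(C)C)C(C)C
Why: Silylation selects the free 5-hydroxyl because the 2-hydroxyl is hindered and tied up in a hydrogen bond to the benzoyl carbonyl.

Step 16
Reactants: 24 2-hydroxy-4-methoxy-5-(triisopropylsilyloxy)benzophenone
Product: 27 ethyl 6-methoxy-3-phenyl-5-(triisopropylsilyloxy)-1-benzofuran-2-carboxylate, via aryloxyacetate 25 (not isolated), via aldol adduct 26 (not isolated)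
Conditions: BrCH2CO2Et, K2CO3, acetone, reflux; then DBU, DMF, 80 °C
Reagents that add atoms: ethyl bromoacetate, CCOC(=O)CBr
Why: Rap–Stoermer-type annulation, i.e. O-alkylation of the remaining phenol by the α-bromo ester, intramolecular aldol addition of the ester enolate to the diaryl ketone and dehydration driven by aromatisation to the benzofuran.

Step 17
Reactants: 27 ethyl 6-methoxy-3-phenyl-5-(triisopropylsilyloxy)-1-benzofuran-2-carboxylate
Product: 28 [6-methoxy-3-phenyl-5-(triisopropylsilyloxy)-1-benzofuran-2-yl]methanol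
Conditions: i-Bu2AlH, CH2Cl2, −78 → 0 °C; Rochelle salt work-up
Reagents that add atoms: none
Why: i-Bu2AlH reduces the heteroaryl ester to the primary alcohol at low temperature without touching the aryl silyl ether.

Step 18
Reactants: 28 [6-methoxy-3-phenyl-5-(triisopropylsilyloxy)-1-benzofuran-2-yl]methanol
Product: 30 2-(chloromethyl)-6-methoxy-3-phenyl-5-(triisopropylsilyloxy)-1-benzofuran, via mesylate 29 (not isolated)
Conditions: MsCl, 2,4,6-collidine, LiCl, DMF, 0 °C
Reagents that add atoms: lithium chloride, [Li+].[Cl-]; methanesulfonyl chloride, CS(=O)(=O)Cl (retained only in intermediate 29)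
Why: Collington–Meyers chlorination, in which the mesylate formed in the flask is displaced by chloride (SN2) under non-acidic conditions that the silyl ether tolerates.

Step 19
Reactants: 20 (3R)-3,4-dimethoxy-6-oxo-3-[(2Z)-3-phenylprop-2-en-1-yl]cyclohexa-1,4-dien-1-yl trifluoromethanesulfonate; 30 2-(chloromethyl)-6-methoxy-3-phenyl-5-(triisopropylsilyloxy)-1-benzofuran
Product: 32 (4R)-4,5-dimethoxy-2-{[6-methoxy-3-phenyl-5-(triisopropylsilyloxy)-1-benzofuran-2-yl]methyl}-4-[(2Z)-3-phenylprop-2-en-1-yl]cyclohexa-2,5-dien-1-one, via benzylic zinc chloride 31 (not isolated)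
Conditions: 30, Zn dust, LiCl, THF, 23 °C; then 20, Pd(PPh3)4 (5 mol %), THF, 23 → 40 °C
Reagents that add atoms: zinc, [Zn] (retained only in intermediate 31)
Why: LiCl-assisted zinc insertion into the benzylic chloride gives the organozinc, which undergoes Negishi coupling with the electron-poor enol triflate (oxidative addition to zerovalent palladium, transmetalation, reductive elimination) near room temperature, so the benzylic group is delivered only to C2 and the Z-alkene, the enol ether and C4 are left alone.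

Step 20
Reactants: 32 (4R)-4,5-dimethoxy-2-{[6-methoxy-3-phenyl-5-(triisopropylsilyloxy)-1-benzofuran-2-yl]methyl}-4-[(2Z)-3-phenylprop-2-en-1-yl]cyclohexa-2,5-dien-1-one
Product: 33 (4R)-2-[(5-hydroxy-6-methoxy-3-phenyl-1-benzofuran-2-yl)methyl]-4,5-dimethoxy-4-[(2Z)-3-phenylprop-2-en-1-yl]cyclohexa-2,5-dien-1-one
Conditions: Bu4NF, AcOH, THF, 0 °C
Reagents that add atoms: none
Why: Fluoride cleaves the aryl silyl ether (Si–O to Si–F exchange) while acetic acid buffers the phenoxide, so the dienone should not be exposed to base or heat that could trigger cinnamyl migration.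

**Compound list**

1 | methyl acetoacetate | COC(=O)CC(C)=O | starting material
2 | allyl bromide | C=CCBr | starting material
3 | methyl 3-oxohept-6-enoate | COC(=O)CC(=O)CCC=C | intermediate
4 | ethylene glycol | OCCO | starting material
5 | methyl 2-[2-(but-3-en-1-yl)-1,3-dioxolan-2-yl]acetate | COC(=O)CC1(CCC=C)OCCO1 | intermediate
6 | 2-[2-(but-3-en-1-yl)-1,3-dioxolan-2-yl]ethan-1-ol | OCCC1(CCC=C)OCCO1 | intermediate
7 | rac-2-{2-[2-(oxiran-2-yl)ethyl]-1,3-dioxolan-2-yl}ethan-1-ol | OCCC1(CCC2CO2)OCCO1 | intermediate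
8 | phenylacetylene | C#Cc1ccccc1 | starting material
9 | lithium phenylacetylide | [Li]C#Cc1ccccc1 | intermediate (not isolated)
10 | rac-1-[2-(2-hydroxyethyl)-1,3-dioxolan-2-yl]-6-phenylhex-5-yn-3-ol | OCCC1(CCC(O)CC#Cc2ccccc2)OCCO1 | intermediate
11 | rac-(5Z)-1-[2-(2-hydroxyethyl)-1,3-dioxolan-2-yl]-6-phenylhex-5-en-3-ol | OCCC1(CCC(O)C/C=C\c2ccccc2)OCCO1 | intermediate
12 | 2-{2-[(5Z)-3-oxo-6-phenylhex-5-en-1-yl]-1,3-dioxolan-2-yl}acetaldehyde | O=CCC1(CCC(=O)C/C=C\c2ccccc2)OCCO1 | intermediate (key-step precursor)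
13 | (8S)-8-hydroxy-8-[(2Z)-3-phenylprop-2-en-1-yl]-1,4-dioxaspiro[4.5]decan-7-one | O=C1CC2(OCCO2)CC[C@@]1(C/C=C\c1ccccc1)O | intermediate (key-step product)
14 | (8S)-8-methoxy-8-[(2Z)-3-phenylprop-2-en-1-yl]-1,4-dioxaspiro[4.5]decan-7-one | O=C1CC2(OCCO2)CC[C@@]1(C/C=C\c1ccccc1)OC | intermediate
15 | (8S)-7,8-dimethoxy-8-[(2Z)-3-phenylprop-2-en-1-yl]-1,4-dioxaspiro[4.5]dec-6-ene | COC1=CC2(OCCO2)CC[C@@]1(C/C=C\c1ccccc1)OC | intermediate (not isolated)
16 | (4S)-3,4-dimethoxy-4-[(2Z)-3-phenylprop-2-en-1-yl]cyclohex-2-en-1-one | COC1=CC(=O)CC[C@@]1(C/C=C\c1ccccc1)OC | intermediate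
17 | (4R)-6-hydroxy-3,4-dimethoxy-4-[(2Z)-3-phenylprop-2-en-1-yl]cyclohex-2-en-1-one (C6 epimers) | COC1=CC(=O)C(O)C[C@@]1(C/C=C\c1ccccc1)OC | intermediate
18 | (5R)-4,5-dimethoxy-5-[(2Z)-3-phenylprop-2-en-1-yl]cyclohex-3-ene-1,2-dione | COC1=CC(=O)C(=O)C[C@@]1(C/C=C\c1ccccc1)OC | intermediate (not isolated)
19 | (4R)-2-hydroxy-4,5-dimethoxy-4-[(2Z)-3-phenylprop-2-en-1-yl]cyclohexa-2,5-dien-1-one | COC1=CC(=O)C(O)=C[C@@]1(C/C=C\c1ccccc1)OC | intermediate
20 | (3R)-3,4-dimethoxy-6-oxo-3-[(2Z)-3-phenylprop-2-en-1-yl]cyclohexa-1,4-dien-1-yl trifluoromethanesulfonate | COC1=CC(=O)C(OS(=O)(=O)C(F)(F)F)=C[C@@]1(C/C=C\c1ccccc1)OC | intermediate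
21 | 2-hydroxy-4-methoxybenzophenone | COc1ccc(C(=O)c2ccccc2)c(O)c1 | starting material
22 | potassium 5-benzoyl-4-hydroxy-2-methoxyphenyl sulfate | COc1cc(O)c(C(=O)c2ccccc2)cc1OS(=O)(=O)[O-].[K+] | intermediate (not isolated)
23 | 2,5-dihydroxy-4-methoxybenzophenone | COc1cc(O)c(C(=O)c2ccccc2)cc1O | intermediate
24 | 2-hydroxy-4-methoxy-5-(triisopropylsilyloxy)benzophenone | COc1cc(O)c(C(=O)c2ccccc2)cc1O[Si](C(C)C)(C(C)C)C(C)C | intermediate
25 | ethyl 2-[2-benzoyl-5-methoxy-4-(triisopropylsilyloxy)phenoxy]acetate | CCOC(=O)COc1cc(OC)c(O[Si](C(C)C)(C(C)C)C(C)C)cc1C(=O)c1ccccc1 | intermediate (not isolated)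
26 | ethyl 3-hydroxy-6-methoxy-3-phenyl-5-(triisopropylsilyloxy)-2,3-dihydro-1-benzofuran-2-carboxylate | CCOC(=O)C1Oc2cc(OC)c(O[Si](C(C)C)(C(C)C)C(C)C)cc2C1(O)c1ccccc1 | intermediate (not isolated)
27 | ethyl 6-methoxy-3-phenyl-5-(triisopropylsilyloxy)-1-benzofuran-2-carboxylate | CCOC(=O)c1oc2cc(OC)c(O[Si](C(C)C)(C(C)C)C(C)C)cc2c1-c1ccccc1 | intermediate
28 | [6-methoxy-3-phenyl-5-(triisopropylsilyloxy)-1-benzofuran-2-yl]methanol | OCc1oc2cc(OC)c(O[Si](C(C)C)(C(C)C)C(C)C)cc2c1-c1ccccc1 | intermediate
29 | [6-methoxy-3-phenyl-5-(triisopropylsilyloxy)-1-benzofuran-2-yl]methyl methanesulfonate | CS(=O)(=O)OCc1oc2cc(OC)c(O[Si](C(C)C)(C(C)C)C(C)C)cc2c1-c1ccccc1 | intermediate (not isolated)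
30 | 2-(chloromethyl)-6-methoxy-3-phenyl-5-(triisopropylsilyloxy)-1-benzofuran | ClCc1oc2cc(OC)c(O[Si](C(C)C)(C(C)C)C(C)C)cc2c1-c1ccccc1 | intermediate
31 | {[6-methoxy-3-phenyl-5-(triisopropylsilyloxy)-1-benzofuran-2-yl]methyl}zinc chloride | Cl[Zn]Cc1oc2cc(OC)c(O[Si](C(C)C)(C(C)C)C(C)C)cc2c1-c1ccccc1 | intermediate (not isolated)
32 | (4R)-4,5-dimethoxy-2-{[6-methoxy-3-phenyl-5-(triisopropylsilyloxy)-1-benzofuran-2-yl]methyl}-4-[(2Z)-3-phenylprop-2-en-1-yl]cyclohexa-2,5-dien-1-one | COC1=CC(=O)C(Cc2oc3cc(OC)c(O[Si](C(C)C)(C(C)C)C(C)C)cc3c2-c2ccccc2)=C[C@@]1(C/C=C\c1ccccc1)OC | intermediate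
33 | (4R)-2-[(5-hydroxy-6-methoxy-3-phenyl-1-benzofuran-2-yl)methyl]-4,5-dimethoxy-4-[(2Z)-3-phenylprop-2-en-1-yl]cyclohexa-2,5-dien-1-one | COC1=CC(=O)C(Cc2oc3cc(OC)c(O)cc3c2-c2ccccc2)=C[C@@]1(C/C=C\c1ccccc1)OC | target

**Step count and risks**

Total steps: 20. Longest linear sequence: 15 (steps 1–13, 19, 20); the benzofuran branch is steps 14–18.

Steps most likely to fail:

1. Step 8. The chiral carbene may discriminate poorly between the two ketone faces, because both flanking groups are primary alkyl chains, and prolonged exposure to base could erode the Z geometry. Fallback, from 12 back to 13: ring closure with an achiral precatalyst (3-benzyl-5-(2-hydroxyethyl)-4-methylthiazolium chloride, Et3N, toluene) should give the racemic ketol F1. Its potassium alkoxide (KN(SiMe3)2, THF, −78 °C) is acylated with (1S)-camphanic chloride and the diastereomeric esters are separated by chromatography or crystallisation. The (8S)-camphanate F2 is then cleaved with K2CO3 in MeOH to return 13, so that a classical resolution replaces catalyst control.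

2. Step 10. The enolate may be methylated on carbon instead of oxygen, β-elimination may open the dioxolane before methylation, or water may capture the dialkoxyallyl cation at the hindered terminus during unmasking. Fallback, from 14 to 16: aqueous HCl in THF removes the ketal to give the enolised 1,3-dione F3. Me3SiCHN2 in toluene–MeOH should then methylate both enol oxygens to give 16 together with the regioisomeric enol ether F4, which are separated by chromatography. F4 is returned to F3 with dilute aqueous acid and recycled.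

3. Step 19. Wurtz-type homocoupling may occur during zinc insertion into the electron-rich heteroarylmethyl chloride, or slow transmetalation may leave the triflate to be reduced or hydrolysed. Fallback, from 16 and 30 to 32: the kinetic enolate of 16 (LiN(i-Pr)2, THF, −78 °C) is alkylated at C2 with 30 (NaI catalysis, Stork–Danheiser alkylation) to give the 6-alkylated ketone F5. Conversion to the trimethylsilyl dienol ether F6 (LiN(i-Pr)2, Me3SiCl) and Saegusa–Ito oxidation with Pd(OAc)2 in MeCN should give 32. This bypasses steps 11–13 but leaves the position of the new double bond (ring versus benzylidene) to the β-hydride elimination, which is why it is held in reserve.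

**Further compounds**

F1 | step 8 | rac-8-hydroxy-8-[(2Z)-3-phenylprop-2-en-1-yl]-1,4-dioxaspiro[4.5]decan-7-one | O=C1CC2(OCCO2)CCC1(C/C=C\c1ccccc1)O
F2 | step 8 | (8S)-7-oxo-8-[(2Z)-3-phenylprop-2-en-1-yl]-1,4-dioxaspiro[4.5]decan-8-yl (1S,4R)-4,7,7-trimethyl-3-oxo-2-oxabicyclo[2.2.1]heptane-1-carboxylate | O=C1CC2(OCCO2)CC[C@@]1(C/C=C\c1ccccc1)OC(=O)[C@@]12CC[C@@](C)(C(=O)O1)C2(C)C
F3 | step 10 | (4S)-4-methoxy-4-[(2Z)-3-phenylprop-2-en-1-yl]cyclohexane-1,3-dione | O=C1CC(=O)CC[C@@]1(C/C=C\c1ccccc1)OC
F4 | step 10 | (6S)-3,6-dimethoxy-6-[(2Z)-3-phenylprop-2-en-1-yl]cyclohex-2-en-1-one | O=C1C=C(OC)CC[C@@]1(C/C=C\c1ccccc1)OC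
F5 | step 19 | (4R)-3,4-dimethoxy-6-{[6-methoxy-3-phenyl-5-(triisopropylsilyloxy)-1-benzofuran-2-yl]methyl}-4-[(2Z)-3-phenylprop-2-en-1-yl]cyclohex-2-en-1-one (C6 epimers) | COC1=CC(=O)C(Cc2oc3cc(OC)c(O[Si](C(C)C)(C(C)C)C(C)C)cc3c2-c2ccccc2)C[C@@]1(C/C=C\c1ccccc1)OC
F6 | step 19 | {[(4R)-3,4-dimethoxy-6-{[6-methoxy-3-phenyl-5-(triisopropylsilyloxy)-1-benzofuran-2-yl]methyl}-4-[(2Z)-3-phenylprop-2-en-1-yl]cyclohexa-1,5-dien-1-yl]oxy}trimethylsilane | COC1=CC(O[Si](C)(C)C)=C(Cc2oc3cc(OC)c(O[Si](C(C)C)(C(C)C)C(C)C)cc3c2-c2ccccc2)C[C@@]1(C/C=C\c1ccccc1)OC
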